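Ring A is dismantled last. Its two adjacent methoxy groups at C6 and C7 are the mark of symmetric 2,3-dimethoxybuta-1,3-diene. The arene is therefore traced back to a [4+2] addition across the C4a=C8a bond of a monocyclic ring B enone. In one flask the cycloaddition forges C4a–C5 and C8–C8a. Loss of HBr plus two hydrogens then gives the 6,7-dimethoxytetralone, whose C4 carbonyl later delivers the C3 formyl group and the C3=C4 bond. The precursor is a trans-4-aryl-2-bromo-5-(silyloxymethyl)cyclohex-2-enone. Its C2 centre comes from an enamine-catalysed nitro-Michael addition, and C1 is relayed from C2 during ring closure.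

Key step: step 8

Remark (numbering): locants C1–C8a, C9 (CH2O carbon on C2) and C10 (formyl carbon on C3) always follow the target. Ar = 3-methoxy-4-(triisopropylsilyloxy)phenyl. TBS = tert-butyldimethylsilyl.

Remark (descriptors): the target is trans-(1S,2R). The same spatial arrangement reads (4R,5S) in the bromoenone and (3S,4S) in the tetralone, because only the CIP ranking changes.

Remark (design): ring B is not made by adding an arylacetaldehyde enamine to a β-substituted enone, a pairing without sound precedent. The polarity is reversed to linear aldehyde plus nitrostyrene. C2 carries a non-acidifying CH2OTBS group, so it can be neither epimerised nor dehydrogenated.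

Assumption: the α-aryl aldehyde centre of the ring-closure substrate equilibrates faster than the ring closes, so C1 follows the fixed C2 centre.

Step 1
Reactants: 1 2-methoxy-4-[(E)-2-nitroethenyl]phenol
Product: 2 triisopropyl{2-methoxy-4-[(E)-2-nitroethenyl]phenoxy}silane
Conditions: TIPSCl, imidazole, DMF, rt
Reagents that add atoms: triisopropylsilyl chloride, CC(C)[Si](Cl)(C(C)C)C(C)C
Why: Silyl ether formation at the acidic phenol is fast, and the bulky TIPS group is chosen because it must outlast amine, DBU and enolate chemistry yet fall to fluoride at the end.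

Step 2
Reactants: 3 4-methylpent-4-en-1-ol
Product: 4 4-methylpent-4-enal
Conditions: TEMPO (cat.), PhI(OAc)2, CH2Cl2, rt
Reagents that add atoms: none
Why: The TEMPO (oxoammonium) oxidation of a primary alcohol stops at the aldehyde and leaves untouched the 1,1-disubstituted alkene that masks the future C4 methyl ketone.

Step 3
Reactants: 2 nitrostyrene TIPS ether; 4 4-methylpent-4-enal
Product: 6 (2S)-2-[(1R)-1-Ar-2-nitroethyl]-4-methylpent-4-en-1-ol, via nitro aldehyde 5 (not isolated)
Conditions: (R)-2-[diphenyl(trimethylsilyloxy)methyl]pyrrolidine (10 mol %), 4-nitrophenol (10 mol %), toluene, 0 °C to rt; then MeOH, NaBH4, 0 °C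
Reagents that add atoms: none
Why: In this asymmetric enamine-catalysed Michael addition of a linear aldehyde to a β-nitrostyrene, the E-enamine is shielded on one face by the CPh2OTMS group of the (R)-catalyst and attacks through the usual synclinal arrangement to give the syn adduct with C2 (S) and C1 (R), and borohydride reduction in the same flask removes the epimerisable formyl group so that C2 becomes a permanent stereochemical anchor.

Step 4
Reactants: 6 nitro alcohol
Product: 7 tert-butyl{[(2S)-2-[(1R)-1-Ar-2-nitroethyl]-4-methylpent-4-enyl]oxy}dimethylsilane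
Conditions: TBSCl, imidazole, CH2Cl2, rt
Reagents that add atoms: tert-butyldimethylsilyl chloride, CC(C)(C)[Si](C)(C)Cl
Why: This is standard silyl ether formation at the only free hydroxyl group and touches no stereocentre.

Step 5
Reactants: 7 nitro alkene TBS ether
Product: 9 (2R,3S)-2-Ar-3-[(tert-butyldimethylsilyloxy)methyl]-5-oxohexanal, via sodium nitronate 8 (not isolated)
Conditions: NaOMe (1.0 equiv), MeOH/CH2Cl2, 0 °C; O3, −78 °C (Sudan Red 7B end point); Me2S, −78 °C to rt
Reagents that add atoms: ozone, [O-][O+]=O
Why: In this oxidative Nef reaction (nitronate ozonolysis) combined with alkene ozonolysis, ozone cleaves the electron-rich C=N bond to the C8a aldehyde and the methallyl C=C bond to the C4 methyl ketone in one operation, the base ends up as NaNO2 so the medium finishes neutral, and the dye end point keeps excess ozone away from the aryl ring.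

Step 6
Reactants: 9 keto aldehyde
Product: 10 (4S,5S)-4-Ar-5-[(tert-butyldimethylsilyloxy)methyl]cyclohex-2-en-1-one (trans)
Conditions: Bn2NH·CF3CO2H (0.3 equiv), toluene, 50 °C
Reagents that add atoms: none
Why: In this intramolecular aldol condensation under secondary-ammonium catalysis, only closure of the methyl carbon C4a onto the C8a aldehyde gives an unstrained ring, the α-aryl aldehyde centre C1 equilibrates rapidly through its enamine, and closure runs through the chair with Ar and CH2OTBS both equatorial, so C1 is inverted into the trans arrangement dictated by the fixed C2 centre.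

Step 7
Reactants: 10 trans-enone
Product: 12 (4R,5S)-2-bromo-4-Ar-5-[(tert-butyldimethylsilyloxy)methyl]cyclohex-2-en-1-one, via dibromide 11 (not isolated)
Conditions: Br2 (1.0 equiv), CH2Cl2, −78 to −20 °C; then Et3N, 0 °C to rt
Reagents that add atoms: bromine, BrBr
Why: In this bromination–dehydrobromination, Br2 adds anti across C4a=C8a, Et3N removes the acidic C4a–H and bromide leaves from C8a (E1cB) so that bromine stays at C4a only, and a single equivalent at low temperature favours the alkene over the aryl ring.

Step 8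
Reactants: 12 bromoenone; 13 2,3-dimethoxybuta-1,3-diene
Product: 16 (3S,4S)-4-Ar-3-[(tert-butyldimethylsilyloxy)methyl]-6,7-dimethoxy-3,4-dihydronaphthalen-1(2H)-one, via bromo adduct 14 (not isolated), via dienone 15 (not isolated)
Conditions: 13 (4 equiv), BHT (cat.), toluene, 110 °C, sealed tube; then 0 °C, DBU (2 equiv), activated MnO2 (10 equiv), 0 °C to rt
Reagents that add atoms: none
Why: Bromine at C4a makes the C4a=C8a bond a better acceptor, and the donor-substituted diene in its s-cis form adds to it suprafacially in a normal-electron-demand Diels–Alder reaction, so ring A closes in one concerted [4+2] event that forms C4a–C5 and C8–C8a. The closest known reaction type is the cycloaddition of 2-halocycloalkenones to 2,3-dialkoxy- or silyloxybutadienes followed by dehydrohalogenation and dehydrogenation to benzo-fused ketones. The diene should approach anti to the C1 aryl group and give cis-fused 14 with Br-4a and H-8a on the aryl face; because these two are syn, DBU takes the antiperiplanar H-5 instead and gives the push–pull dienone 15. MnO2 then removes H-8 and H-8a from this cyclohexadiene, so both transient stereocentres (C4a, C8a) vanish and no new stereocentre survives. The symmetric diene 13 removes any regiochemical question, and endo/exo and facial outcomes are erased on aromatisation. The selectivity needed is aromatisation of the new ring without touching C1–H or C2–H, which is secured because C2 bears no acidifying group, C1–H is not conjugated to the carbonyl in 14 or 15, MnO2 does not abstract hydride from the diarylmethine position as quinone oxidants can, and adding it together with DBU keeps the base-sensitive dihydro stage short.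

Step 9
Reactants: 16 tetralone; 17 2,2,2-trifluoroethyl formate
Product: 18 (2Z,3R,4S)-4-Ar-3-[(tert-butyldimethylsilyloxy)methyl]-2-(hydroxymethylidene)-6,7-dimethoxy-3,4-dihydronaphthalen-1(2H)-one
Conditions: LiHMDS (1.2 equiv), THF, −78 °C; 17, −78 to −40 °C; then AcOH
Reagents that add atoms: none
Why: This crossed Claisen condensation (α-formylation) occurs at the only enolisable position C3 with an activated formate at low temperature, which avoids alkoxide-rich conditions that could attack the aryl silyl ether, and the product rests as the chelated Z-enol while C1 and C2 are not acidic.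

Step 10
Reactants: 18 hydroxymethylidene ketone
Product: 19 (2E,3R,4S)-4-Ar-3-[(tert-butyldimethylsilyloxy)methyl]-2-(isopropoxymethylidene)-6,7-dimethoxy-3,4-dihydronaphthalen-1(2H)-one
Conditions: iPrI, K2CO3, acetone, 50 °C
Reagents that add atoms: 2-iodopropane, CC(C)I
Why: Williamson-type O-alkylation of the vinylogous acid with a secondary iodide goes to the exposed formyl oxygen because C-alkylation would create a quaternary C3, and the enol ether geometry is of no consequence for the next step.

Step 11
Reactants: 19 isopropoxymethylidene ketone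
Product: 21 (1S,2R)-1-Ar-2-[(tert-butyldimethylsilyloxy)methyl]-6,7-dimethoxy-1,2-dihydronaphthalene-3-carbaldehyde, via allylic alcohol 20 (not isolated)
Conditions: DIBAL-H (1.5 equiv), CH2Cl2, −78 °C; then 1 M aq. HCl, THF, 0 °C
Reagents that add atoms: water, O
Why: This is 1,2-reduction of the vinylogous ester followed by acid-induced allylic transposition (the exocyclic counterpart of the Stork–Danheiser sequence), in which the benzylic C4 alcohol ionises to an alkoxyallyl cation, water adds at C10 and propan-2-ol leaves to give the ring-A-conjugated C3=C4 enal, so the passing C4 carbinol centre is destroyed and C1 and C2 are not involved.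

Step 12
Reactants: 21 bis-silyl enal
Product: 22 (1S,2R)-1-(4-hydroxy-3-methoxyphenyl)-2-(hydroxymethyl)-6,7-dimethoxy-1,2-dihydronaphthalene-3-carbaldehyde (CNP0485134.1)
Conditions: TBAF (3 equiv), AcOH (3 equiv), THF, 0 °C to rt
Reagents that add atoms: none
Why: Fluoride-induced desilylation buffered with acetic acid cleaves the phenolic TIPS and the primary TBS ether while keeping the medium too weakly basic to deprotonate the γ-position C2–H of the enal or to disturb C1.

Compound list
1 | 2-methoxy-4-[(E)-2-nitroethenyl]phenol | COc1cc(/C=C/[N+](=O)[O-])ccc1O | starting material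
2 | triisopropyl{2-methoxy-4-[(E)-2-nitroethenyl]phenoxy}silane | COc1cc(/C=C/[N+](=O)[O-])ccc1O[Si](C(C)C)(C(C)C)C(C)C | intermediate
3 | 4-methylpent-4-en-1-ol | CC(=C)CCCO | starting material
4 | 4-methylpent-4-enal | CC(=C)CCC=O | intermediate
5 | (2S)-2-[(1R)-1-Ar-2-nitroethyl]-4-methylpent-4-enal (syn Michael adduct) | COc1cc([C@H](C[N+](=O)[O-])[C@@H](C=O)CC(C)=C)ccc1O[Si](C(C)C)(C(C)C)C(C)C | intermediate
6 | (2S)-2-[(1R)-1-Ar-2-nitroethyl]-4-methylpent-4-en-1-ol | COc1cc([C@H](C[N+](=O)[O-])[C@@H](CO)CC(C)=C)ccc1O[Si](C(C)C)(C(C)C)C(C)C | intermediate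
7 | TBS ether of 6 | COc1cc([C@H](C[N+](=O)[O-])[C@@H](CO[Si](C)(C)C(C)(C)C)CC(C)=C)ccc1O[Si](C(C)C)(C(C)C)C(C)C | intermediate
8 | sodium nitronate of 7 | [Na+].COc1cc([C@H](C=[N+]([O-])[O-])[C@@H](CO[Si](C)(C)C(C)(C)C)CC(C)=C)ccc1O[Si](C(C)C)(C(C)C)C(C)C | intermediate
9 | (2R,3S)-2-Ar-3-[(TBS-oxy)methyl]-5-oxohexanal (drawn as formed; the aldehyde α-centre C1 is labile) | COc1cc([C@H](C=O)[C@@H](CO[Si](C)(C)C(C)(C)C)CC(C)=O)ccc1O[Si](C(C)C)(C(C)C)C(C)C | intermediate
10 | (4S,5S)-4-Ar-5-[(TBS-oxy)methyl]cyclohex-2-en-1-one, trans | COc1cc([C@H]2C=CC(=O)C[C@@H]2CO[Si](C)(C)C(C)(C)C)ccc1O[Si](C(C)C)(C(C)C)C(C)C | intermediate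
11 | 2,3-dibromo-4-Ar-5-[(TBS-oxy)methyl]cyclohexanone, anti (diaxial) adduct, Br at C8a on the Ar face, Br at C4a on the opposite face | COc1cc([C@H]2[C@@H](Br)[C@H](Br)C(=O)C[C@@H]2CO[Si](C)(C)C(C)(C)C)ccc1O[Si](C(C)C)(C(C)C)C(C)C | intermediate
12 | (4R,5S)-2-bromo-4-Ar-5-[(TBS-oxy)methyl]cyclohex-2-en-1-one, trans | COc1cc([C@H]2C=C(Br)C(=O)C[C@@H]2CO[Si](C)(C)C(C)(C)C)ccc1O[Si](C(C)C)(C(C)C)C(C)C | intermediate
13 | 2,3-dimethoxybuta-1,3-diene | C=C(OC)C(=C)OC | starting material
14 | cis-fused cycloadduct (target numbering): 4a-bromo-1-Ar-2-[(TBS-oxy)methyl]-6,7-dimethoxy-2,3,4a,5,8,8a-hexahydro-1H-naphthalen-4-one, Br-4a and H-8a on the Ar face | COc1cc([C@H]2[C@@H]3CC(OC)=C(OC)C[C@]3(Br)C(=O)C[C@@H]2CO[Si](C)(C)C(C)(C)C)ccc1O[Si](C(C)C)(C(C)C)C(C)C | intermediate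
15 | dienone (target numbering): 1-Ar-2-[(TBS-oxy)methyl]-6,7-dimethoxy-2,3,8,8a-tetrahydro-1H-naphthalen-4-one, double bonds C4a=C5 and C6=C7, H-8a on the Ar face | COc1cc([C@H]2[C@@H]3CC(OC)=C(OC)C=C3C(=O)C[C@@H]2CO[Si](C)(C)C(C)(C)C)ccc1O[Si](C(C)C)(C(C)C)C(C)C | intermediate
16 | (3S,4S)-4-Ar-3-[(TBS-oxy)methyl]-6,7-dimethoxy-3,4-dihydronaphthalen-1(2H)-one, trans | COc1cc([C@H]2c3cc(OC)c(OC)cc3C(=O)C[C@@H]2CO[Si](C)(C)C(C)(C)C)ccc1O[Si](C(C)C)(C(C)C)C(C)C | intermediate
17 | 2,2,2-trifluoroethyl formate | O=COCC(F)(F)F | starting material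
18 | (2Z,3R,4S)-2-(hydroxymethylidene) derivative of 16 | COc1cc([C@H]2c3cc(OC)c(OC)cc3C(=O)/C(=C\O)[C@@H]2CO[Si](C)(C)C(C)(C)C)ccc1O[Si](C(C)C)(C(C)C)C(C)C | intermediate
19 | (2E,3R,4S)-2-(isopropoxymethylidene) derivative of 16 | COc1cc([C@H]2c3cc(OC)c(OC)cc3C(=O)/C(=C/OC(C)C)[C@@H]2CO[Si](C)(C)C(C)(C)C)ccc1O[Si](C(C)C)(C(C)C)C(C)C | intermediate
20 | C4 allylic alcohol from 19 (C4 carbinol centre left open; both epimers ionise to the same cation) | COc1cc([C@H]2c3cc(OC)c(OC)cc3C(O)/C(=C/OC(C)C)[C@@H]2CO[Si](C)(C)C(C)(C)C)ccc1O[Si](C(C)C)(C(C)C)C(C)C | intermediate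
21 | (1S,2R)-1-Ar-2-[(TBS-oxy)methyl]-6,7-dimethoxy-1,2-dihydronaphthalene-3-carbaldehyde | COc1cc([C@H]2c3cc(OC)c(OC)cc3C=C(C=O)[C@@H]2CO[Si](C)(C)C(C)(C)C)ccc1O[Si](C(C)C)(C(C)C)C(C)C | intermediate
22 | (1S,2R)-1-(4-hydroxy-3-methoxyphenyl)-2-(hydroxymethyl)-6,7-dimethoxy-1,2-dihydronaphthalene-3-carbaldehyde | COc1cc([C@H]2c3cc(OC)c(OC)cc3C=C(C=O)[C@@H]2CO)ccc1O | target

Total step count: 12. Longest linear sequence: 11 (steps 1, 3–12, or equally steps 2–12).

Steps most likely to fail

Step 8. The cycloaddition at the hindered, only moderately activated C4a=C8a bond may be too slow, so that thermal polymerisation of the diene outruns it.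
- The fallback sets out from 12 and rejoins the route at 15, and hence 16.
- Palladium-catalysed C–S coupling of 12 with thiophenol (Pd2(dba)3, Xantphos, iPr2NEt, dioxane) would give the 2-(phenylthio)enone F1.
- One equivalent of mCPBA at −78 °C would then give the 2-(phenylsulfinyl)enone F2, as a mixture at sulfur.
- The sulfinyl and carbonyl oxygens chelate ZnBr2, a Lewis acid mild enough for the diene. Diene 13 can therefore add at or below room temperature to give the cis-fused sulfinyl adduct F3.
- Warming in toluene expels benzenesulfenic acid by thermal syn elimination, without base, to give 15. MnO2 then aromatises 15 to 16.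

Step 6. Inversion at C1 may be incomplete before ring closure, or the new double bond may drift out of conjugation towards the aryl group under prolonged amine catalysis.
- The fallback sets out from 9 and returns at 10.
- Catalytic DBU in CH2Cl2 lets C1 epimerise and the aldol addition run reversibly. The material should then collect in the all-equatorial chair aldol F4, where the preference for an equatorial aryl group is larger than in the half-chair enone.
- MsCl and Et3N at 0 °C take F4 through the mesylate F5 to 10 by E1cB elimination. Under these conditions C1–H is not acidic until the product has formed.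

Step 7. Electrophilic bromination of the electron-rich aryl ring may compete with addition to the electron-poor alkene.
- The fallback sets out from 10 and rejoins the route at 15.
- α-Iodination with I2 and pyridine in CH2Cl2 runs by conjugate addition of pyridine, iodination of the resulting enolate and elimination. No electrophile strong enough for the aryl ring is present, and the product is the 2-iodoenone F6.
- F6 takes the place of 12 in step 8. Cycloaddition with 13 gives the iodo adduct F7, and DBU removes HI to reach 15.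

Further compounds
F1 | step 8 | (4R,5S)-4-Ar-2-(phenylthio)-5-[(TBS-oxy)methyl]cyclohex-2-en-1-one | COc1cc([C@H]2C=C(Sc3ccccc3)C(=O)C[C@@H]2CO[Si](C)(C)C(C)(C)C)ccc1O[Si](C(C)C)(C(C)C)C(C)C
F2 | step 8 | 4-Ar-2-(phenylsulfinyl)-5-[(TBS-oxy)methyl]cyclohex-2-en-1-one, ring centres as in 12, mixture at sulfur | COc1cc([C@H]2C=C(S(=O)c3ccccc3)C(=O)C[C@@H]2CO[Si](C)(C)C(C)(C)C)ccc1O[Si](C(C)C)(C(C)C)C(C)C
F3 | step 8 | cis-fused 4a-(phenylsulfinyl) cycloadduct, sulfur and H-8a on the Ar face | COc1cc([C@H]2[C@@H]3CC(OC)=C(OC)C[C@]3(S(=O)c4ccccc4)C(=O)C[C@@H]2CO[Si](C)(C)C(C)(C)C)ccc1O[Si](C(C)C)(C(C)C)C(C)C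
F4 | step 6 | all-equatorial 4-Ar-3-hydroxy-5-[(TBS-oxy)methyl]cyclohexanone | COc1cc([C@H]2[C@H](O)CC(=O)C[C@@H]2CO[Si](C)(C)C(C)(C)C)ccc1O[Si](C(C)C)(C(C)C)C(C)C
F5 | step 6 | methanesulfonate of F4 | COc1cc([C@H]2[C@H](OS(C)(=O)=O)CC(=O)C[C@@H]2CO[Si](C)(C)C(C)(C)C)ccc1O[Si](C(C)C)(C(C)C)C(C)C
F6 | step 7 | (4R,5S)-4-Ar-2-iodo-5-[(TBS-oxy)methyl]cyclohex-2-en-1-one | COc1cc([C@H]2C=C(I)C(=O)C[C@@H]2CO[Si](C)(C)C(C)(C)C)ccc1O[Si](C(C)C)(C(C)C)C(C)C
F7 | step 7 | cis-fused 4a-iodo cycloadduct, I-4a and H-8a on the Ar face | COc1cc([C@H]2[C@@H]3CC(OC)=C(OC)C[C@]3(I)C(=O)C[C@@H]2CO[Si](C)(C)C(C)(C)C)ccc1O[Si](C(C)C)(C(C)C)C(C)C
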